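**Retrosynthetic overview**

1. The target is three (2R)-7,8,4'-trioxygenated flavan units joined C4→C6 twice. The two upper units are 2,3-cis-3,4-trans flavan-3-ols and the lowest is an all-cis flavan-3,4-diol; both C4–C6 bonds are cut back to one protected monomer 16.
2. The strategy rests on ring A of every unit: O1 sits on C8a and a hydroxyl on the neighbouring C8, beside the 7-oxygen. This pair is what an alkoxide leaves on adding to a C8–C8a aryne when the C8 carbanion is then oxidised, so the pyran ring is closed at O1–C8a from the para-alkoxy, meta-bromo aryl carbinol 11.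
3. The C2/C3/C4 triad of 11 is built open-chain: C4 and C3 by anti-selective asymmetric borylallylboration–oxidation of aldehyde 2 (then acetonide), C2 by Felkin–Anh reduction of aryl ketone 10.
4. Assembly: 16 → C6-brominated C4-thioether acetate 19, which arylates 16 to dimer 20; the acetonide of 20 → thioether 22, which arylates 16 to trimer 23. Each arylation goes trans to the participating 3-acetate.
5. Ring order: dioxolane (step 3), pyran ring of each unit (step 8), then the interflavan bonds (steps 13 and 16); the end is methanolysis, acetonide hydrolysis and hydrogenolysis of nine benzyl ethers and one bromine.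

Key step: step 8

Assumption: (−)-Ipc2BH, the borane from (+)-α-pinene, is taken to deliver the allyl unit to the Si face of aldehyde 2, as the parent B-allyl reagent of this series does; if the opposite sense were found, the enantiomeric borane would be used.

**Route**

Step 1
Reactants: 1 3-bromo-4-hydroxybenzaldehyde
Product: 2 4-(benzyloxy)-3-bromobenzaldehyde
Conditions: BnBr, K2CO3, DMF, rt
Reagents that add atoms: benzyl bromide, BrCc1ccccc1
Why: Williamson ether synthesis on the formyl-acidified phenol installs the benzyl ether that ends as the 7-O-benzyl group and should survive every step up to the final hydrogenolysis.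

Step 2
Reactants: 2 4-(benzyloxy)-3-bromobenzaldehyde
Product: 4 (1R,2S)-1-[4-(benzyloxy)-3-bromophenyl]but-3-ene-1,2-diol, via anti-boryl homoallyl borinate 3 (not isolated)
Conditions: allenylboronic acid pinacol ester, (−)-Ipc2BH, Et2O, −25 → 0 °C; then 2, −78 °C; then 3 M NaOH, 30% H2O2, 0 °C → rt
Reagents that add atoms: allenylboronic acid pinacol ester, C=C=CB1OC(C)(C)C(C)(C)O1; hydrogen peroxide, OO
Why: Asymmetric allylboration with an (E)-γ-boryl allyl-diisopinocampheylborane made in the flask: the chair Zimmerman–Traxler transition state with the E-boryl group equatorial should give the 1,2-anti adduct 3, the isopinocampheyl groups direct attack to the Si face of the aldehyde and so set the benzylic carbinol (future C4) as R, and peroxide oxidation of the C–B bond with retention gives the adjacent hydroxyl (future C3) as S.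

Step 3
Reactants: 4 (1R,2S)-1-[4-(benzyloxy)-3-bromophenyl]but-3-ene-1,2-diol
Product: 5 (4R,5S)-4-[4-(benzyloxy)-3-bromophenyl]-5-ethenyl-2,2-dimethyl-1,3-dioxolane (cis)
Conditions: Me2C(OMe)2, PPTS (cat.), CH2Cl2, rt
Reagents that add atoms: 2,2-dimethoxypropane, COC(C)(C)OC
Why: Acid-catalysed transketalisation ties the anti-1,2-diol into the cis-4,5-disubstituted dioxolane, masking O3 so that only the future O1 can act as the nucleophile in step 8.

Step 4
Reactants: 5 (4R,5S)-4-[4-(benzyloxy)-3-bromophenyl]-5-ethenyl-2,2-dimethyl-1,3-dioxolane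
Product: 6 (4R,5R)-5-[4-(benzyloxy)-3-bromophenyl]-2,2-dimethyl-1,3-dioxolane-4-carbaldehyde (cis)
Conditions: O3, CH2Cl2, −78 °C (Sudan III end point); then Me2S, −78 °C → rt
Reagents that add atoms: ozone, O=[O+][O-]
Why: Ozonolysis with reductive work-up cleaves the terminal alkene much faster than ozone attacks the bromoarene or the benzyl ether at −78 °C, and the configurationally labile cis aldehyde is used at once without chromatography.

Step 5
Reactants: 6 (4R,5R)-5-[4-(benzyloxy)-3-bromophenyl]-2,2-dimethyl-1,3-dioxolane-4-carbaldehyde; 7 1-(benzyloxy)-4-bromobenzene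
Product: 9 [4-(benzyloxy)phenyl][(4S,5R)-5-[4-(benzyloxy)-3-bromophenyl]-2,2-dimethyl-1,3-dioxolan-4-yl]methanol (both carbinol epimers), via arylmagnesium bromide 8 (not isolated)
Conditions: 7, Mg, THF, rt; then 6, THF, −78 → −40 °C; then H2O
Reagents that add atoms: none
Why: Grignard addition of the aryl nucleophile to the aldehyde forms the C2–aryl bond at a temperature where the aryl bromide of 6 does not exchange; the facial selectivity is of no consequence because the new carbinol centre is erased in step 6.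

Step 6
Reactants: 9 [4-(benzyloxy)phenyl][(4S,5R)-5-[4-(benzyloxy)-3-bromophenyl]-2,2-dimethyl-1,3-dioxolan-4-yl]methanol (epimer mixture)
Product: 10 [4-(benzyloxy)phenyl][(4R,5R)-5-[4-(benzyloxy)-3-bromophenyl]-2,2-dimethyl-1,3-dioxolan-4-yl]methanone
Conditions: Dess–Martin periodinane, pyridine, CH2Cl2, 0 °C → rt
Reagents that add atoms: none
Why: Dess–Martin oxidation under buffered, non-basic conditions should give the aryl ketone without epimerising the α-oxygenated centre of the cis-dioxolane.

Step 7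
Reactants: 10 [4-(benzyloxy)phenyl][(4R,5R)-5-[4-(benzyloxy)-3-bromophenyl]-2,2-dimethyl-1,3-dioxolan-4-yl]methanone
Product: 11 (R)-[4-(benzyloxy)phenyl][(4S,5R)-5-[4-(benzyloxy)-3-bromophenyl]-2,2-dimethyl-1,3-dioxolan-4-yl]methanol
Conditions: L-Selectride, THF, −78 °C; then H2O
Reagents that add atoms: none
Why: Felkin–Anh-controlled reduction with a bulky, non-chelating hydride: attack anti to the dioxolane C–O bond and past the α-hydrogen should set the carbinol (future C2) as R, syn to O3, which is the sense complementary to direct aryl addition to the aldehyde.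

Step 8
Reactants: 11 (R)-[4-(benzyloxy)phenyl][(4S,5R)-5-[4-(benzyloxy)-3-bromophenyl]-2,2-dimethyl-1,3-dioxolan-4-yl]methanol
Product: 15 all-cis (2R)-7-(benzyloxy)-2-[4-(benzyloxy)phenyl]-8-hydroxy-3,4-O-isopropylidenechroman-3,4-diol (acetonide of the 2R,3R,4R diol), via aryne alkoxide 12 (not isolated), via C8 aryllithium 13 (not isolated), via C8 dimethyl boronate 14 (not isolated)
Conditions: LiTMP (from TMPH and n-BuLi, 4 equiv), THF, −78 → −30 °C; B(OMe)3, −78 → 0 °C; AcOH, 30% H2O2, 0 °C → rt
Reagents that add atoms: hydrogen peroxide, OO (the 8-oxygen); trimethyl borate, COB(OC)OC (boron of 14 only, lost on oxidation)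
Why: LiTMP first forms the lithium alkoxide and then removes the only proton ortho to bromine (the other ortho position carries the benzyloxy group), and loss of LiBr gives aryne 12 across the future C8–C8a bond; the alkoxide adds to C8a in a six-membered, 6-exo-dig-type closure that forms O1–C8a and leaves aryllithium 13 at C8, which trimethyl borate converts to boronate 14 and peroxide to phenol 15. The closest known reaction type is the base-induced aryne cyclisation of a haloarene carrying a tethered heteroatom nucleophile with electrophilic interception of the resulting aryl anion, joined to the routine borylation–oxidation of an aryllithium. No stereocentre is formed, and the C–H bonds at the three preset centres are not acidic enough for the amide base, so the triad of 11 should be carried over unchanged. Regiocontrol is needed twice: aryne formation is fixed by the bromine position, and addition at C8a is enforced by the tether (attack at C8 would need a meta-bridged seven-membered ring) and reinforced electronically, because the carbanion then sits at C8 beside the inductively stabilising 7-benzyloxy group. The hindered amide is chosen because it does not add to the aryne, and any C8 anion protonated by the amine should be re-lithiated at this doubly oxygen-flanked position by the excess base before the borate quench.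

Step 9
Reactants: 15 all-cis (2R)-7-(benzyloxy)-2-[4-(benzyloxy)phenyl]-8-hydroxy-3,4-O-isopropylidenechroman-3,4-diol
Product: 16 all-cis (2R)-7,8-bis(benzyloxy)-2-[4-(benzyloxy)phenyl]-3,4-O-isopropylidenechroman-3,4-diol (the monomer)
Conditions: BnBr, K2CO3, DMF, 50 °C
Reagents that add atoms: benzyl bromide, BrCc1ccccc1
Why: Williamson ether synthesis on the hindered but acidic C8 phenol gives the fully protected monomer, which serves as every nucleophilic unit and as the source of both electrophiles.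

Step 10
Reactants: 16 the monomer
Product: 17 6-bromo derivative of 16 (bromine on C6, ortho to the 7-benzyloxy group)
Conditions: NBS, CH2Cl2, −20 → 0 °C, dark
Reagents that add atoms: N-bromosuccinimide, O=C1CCC(=O)N1Br
Why: Electrophilic aromatic bromination should go to C6, the position para to O1 and ortho to O7 of the 1,2,3-trioxygenated ring (C5 is para only to the twisted central 8-alkoxy group and the 4-benzyloxyphenyl ring is far less activated), which caps the site where the upper unit could otherwise self-condense.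

Step 11
Reactants: 17 6-bromo monomer acetonide
Product: 18 (2R,3S,4S)-4-(1,3-benzothiazol-2-ylsulfanyl)-7,8-bis(benzyloxy)-2-[4-(benzyloxy)phenyl]-6-bromochroman-3-ol (2,3-cis-3,4-trans)
Conditions: 2-mercaptobenzothiazole, BF3·OEt2, CH2Cl2, −40 → 0 °C
Reagents that add atoms: 2-mercaptobenzothiazole, Sc1nc2ccccc2s1
Why: Lewis acid-mediated SN1 thiolysis of the benzylic acetal C4–O bond: the cation stabilised by the para 7-benzyloxy group and by O1 is captured by sulfur on the face opposite the C3 oxygen, and the hemiketal left on O3 collapses to the free 3-hydroxyl and acetone on work-up.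

Step 12
Reactants: 18 bromo thioether alcohol
Product: 19 (2R,3S,4S)-4-(1,3-benzothiazol-2-ylsulfanyl)-7,8-bis(benzyloxy)-2-[4-(benzyloxy)phenyl]-6-bromochroman-3-yl acetate
Conditions: Ac2O, pyridine, DMAP (cat.), CH2Cl2, rt
Reagents that add atoms: acetic anhydride, CC(=O)OC(C)=O
Why: DMAP-catalysed acetylation protects the 3-hydroxyl against O-alkylation in the coupling and places a participating group next to C4.

Step 13
Reactants: 19 bromo thioether acetate; 16 the monomer (1.5 equiv)
Product: 20 dimer acetonide: upper unit (2R, 2,3-cis-3,4-trans, 3-O-acetyl, 6-bromo, tri-O-benzyl) bonded from C4 to C6 of a lower unit that is 16 with its acetonide intact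
Conditions: AgBF4, 2,6-di-tert-butyl-4-methylpyridine, 4 Å MS, THF, −20 → 0 °C, dark
Reagents that add atoms: none
Why: Silver-promoted Friedel–Crafts alkylation: Ag+ removes the benzothiazolylthio group, the 3-acetate bridges C4 as an acetoxonium ion on the face of O3, and C6 of 16 (para to O1, ortho to O7) attacks from the opposite face to give the 3,4-trans 4→6 bond, while the hindered pyridine takes up HBF4 so that the acetonide of the nucleophile is not ionised and the C6 bromine of the electrophile prevents self-condensation.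

Step 14
Reactants: 20 dimer acetonide
Product: 21 dimer thioether alcohol: as 20, but the lower unit carries 3-OH and a 3,4-trans 4-(1,3-benzothiazol-2-ylsulfanyl) group in place of the acetonide
Conditions: 2-mercaptobenzothiazole, BF3·OEt2, CH2Cl2, −40 → −10 °C
Reagents that add atoms: 2-mercaptobenzothiazole, Sc1nc2ccccc2s1
Why: The same SN1 thiolysis as in step 11 should convert the acetonide of the lower unit into the C4 thioether without touching the acetate, the aryl bromide or, at low temperature, the interflavan bond.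

Step 15
Reactants: 21 dimer thioether alcohol
Product: 22 dimer thioether diacetate (3-O-acetyl on both units, 4-benzothiazolylthio on the lower unit)
Conditions: Ac2O, pyridine, DMAP (cat.), CH2Cl2, rt
Reagents that add atoms: acetic anhydride, CC(=O)OC(C)=O
Why: DMAP-catalysed acetylation, as in step 12, prepares the second electrophile.

Step 16
Reactants: 22 dimer thioether diacetate; 16 the monomer (1.5 equiv)
Product: 23 protected trimer: 6-bromo-3-O-acetyl upper unit (4→6) 3-O-acetyl middle unit (4→6) lower unit as acetonide, nine benzyl ethers, both interflavan bonds 3,4-trans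
Conditions: AgBF4, 2,6-di-tert-butyl-4-methylpyridine, 4 Å MS, THF, −20 → 0 °C, dark
Reagents that add atoms: none
Why: Second silver-promoted Friedel–Crafts alkylation under the conditions of step 13: anchimeric assistance by the 3-acetate of the middle unit should again deliver the 3,4-trans 4→6 bond, and the only free C6 in the flask is that of 16.

Step 17
Reactants: 23 protected trimer
Product: 24 trimer diol acetonide (3-OH free on the upper and middle units)
Conditions: K2CO3, MeOH/THF, rt
Reagents that add atoms: none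
Why: Base-catalysed transesterification (Zemplén-type methanolysis) removes both acetates under conditions to which the acetonide, the benzyl ethers and the aryl bromide are inert.

Step 18
Reactants: 24 trimer diol acetonide
Product: 25 nona-O-benzyl bromo trimer tetraol (3-OH on the upper and middle units, all-cis 3,4-diol on the lower unit)
Conditions: AcOH/THF/H2O (3:1:1), 40 °C
Reagents that add atoms: none
Why: Specific-acid-catalysed ketal hydrolysis cleaves the acetonide through the tertiary oxocarbenium ion at the isopropylidene carbon, a pathway that does not break the C4–O bond, so the 3,4-cis diol should be released with its configuration intact while the phenols are still benzylated.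

Step 19
Reactants: 25 nona-O-benzyl bromo trimer tetraol
Product: 26 CNP0140823.1 (the target)
Conditions: H2 (1 atm), Pd(OH)2/C, NaOAc, THF/MeOH/H2O, rt
Reagents that add atoms: none
Why: Catalytic hydrogenolysis removes the nine aryl benzyl ethers and the C6 bromine in one operation, with sodium acetate taking up the HBr so that the acid-labile benzylic 4-hydroxyl and the interflavan bonds are not exposed to strong acid.

**Compound list**

1 | 3-bromo-4-hydroxybenzaldehyde | O=Cc1ccc(O)c(Br)c1 | starting material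
2 | 4-(benzyloxy)-3-bromobenzaldehyde | O=Cc1ccc(OCc2ccccc2)c(Br)c1 | intermediate
3 | bis(isopinocampheyl)borinate of (1S)-1-[4-(benzyloxy)-3-bromophenyl]-2-(pinacolboryl)but-3-en-1-ol, 1,2-anti (not isolated) | C=C[C@H](B1OC(C)(C)C(C)(C)O1)[C@H](OB([C@@H]2C[C@@H]3C[C@H]([C@H]2C)C3(C)C)[C@@H]2C[C@@H]3C[C@H]([C@H]2C)C3(C)C)c1ccc(OCc2ccccc2)c(Br)c1 | intermediate
4 | (1R,2S)-1-[4-(benzyloxy)-3-bromophenyl]but-3-ene-1,2-diol | C=C[C@H](O)[C@H](O)c1ccc(OCc2ccccc2)c(Br)c1 | intermediate
5 | (4R,5S)-4-[4-(benzyloxy)-3-bromophenyl]-5-ethenyl-2,2-dimethyl-1,3-dioxolane | C=C[C@@H]1OC(C)(C)O[C@@H]1c1ccc(OCc2ccccc2)c(Br)c1 | intermediate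
6 | (4R,5R)-5-[4-(benzyloxy)-3-bromophenyl]-2,2-dimethyl-1,3-dioxolane-4-carbaldehyde | O=C[C@@H]1OC(C)(C)O[C@@H]1c1ccc(OCc2ccccc2)c(Br)c1 | intermediate
7 | 1-(benzyloxy)-4-bromobenzene | Brc1ccc(OCc2ccccc2)cc1 | starting material
8 | 4-(benzyloxy)phenylmagnesium bromide (not isolated) | Br[Mg]c1ccc(OCc2ccccc2)cc1 | intermediate
9 | [4-(benzyloxy)phenyl][(4S,5R)-5-[4-(benzyloxy)-3-bromophenyl]-2,2-dimethyl-1,3-dioxolan-4-yl]methanol, both carbinol epimers | OC(c1ccc(OCc2ccccc2)cc1)[C@@H]1OC(C)(C)O[C@@H]1c1ccc(OCc2ccccc2)c(Br)c1 | intermediate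
10 | [4-(benzyloxy)phenyl][(4R,5R)-5-[4-(benzyloxy)-3-bromophenyl]-2,2-dimethyl-1,3-dioxolan-4-yl]methanone | O=C(c1ccc(OCc2ccccc2)cc1)[C@@H]1OC(C)(C)O[C@@H]1c1ccc(OCc2ccccc2)c(Br)c1 | intermediate
11 | (R)-[4-(benzyloxy)phenyl][(4S,5R)-5-[4-(benzyloxy)-3-bromophenyl]-2,2-dimethyl-1,3-dioxolan-4-yl]methanol | O[C@H](c1ccc(OCc2ccccc2)cc1)[C@@H]1OC(C)(C)O[C@@H]1c1ccc(OCc2ccccc2)c(Br)c1 | intermediate
12 | lithium alkoxide of 11 with the C–Br and ortho C–H replaced by an aryne triple bond (not isolated) | [Li]O[C@H](c1ccc(OCc2ccccc2)cc1)[C@@H]1OC(C)(C)O[C@@H]1C1=CC=C(OCc2ccccc2)C#C1 | intermediate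
13 | 8-lithio all-cis (2R)-7-(benzyloxy)-2-[4-(benzyloxy)phenyl]-3,4-O-isopropylidenechroman-3,4-diol (not isolated) | c1cc2c(c([Li])c1OCc1ccccc1)O[C@H](c1ccc(OCc3ccccc3)cc1)[C@@H]3OC(C)(C)O[C@@H]32 | intermediate
14 | dimethyl [C8] boronate of the same chroman (not isolated) | c1cc2c(c(B(OC)OC)c1OCc1ccccc1)O[C@H](c1ccc(OCc3ccccc3)cc1)[C@@H]3OC(C)(C)O[C@@H]32 | intermediate
15 | all-cis (2R)-7-(benzyloxy)-2-[4-(benzyloxy)phenyl]-8-hydroxy-3,4-O-isopropylidenechroman-3,4-diol | c1cc2c(c(O)c1OCc1ccccc1)O[C@H](c1ccc(OCc3ccccc3)cc1)[C@@H]3OC(C)(C)O[C@@H]32 | intermediate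
16 | all-cis (2R)-7,8-bis(benzyloxy)-2-[4-(benzyloxy)phenyl]-3,4-O-isopropylidenechroman-3,4-diol (monomer) | c1cc2c(c(OCc3ccccc3)c1OCc1ccccc1)O[C@H](c1ccc(OCc3ccccc3)cc1)[C@@H]3OC(C)(C)O[C@@H]32 | intermediate
17 | 6-bromo derivative of 16 | Brc1cc2c(c(OCc3ccccc3)c1OCc1ccccc1)O[C@H](c1ccc(OCc3ccccc3)cc1)[C@@H]3OC(C)(C)O[C@@H]32 | intermediate
18 | (2R,3S,4S)-4-(1,3-benzothiazol-2-ylsulfanyl)-7,8-bis(benzyloxy)-2-[4-(benzyloxy)phenyl]-6-bromochroman-3-ol | Brc1cc2c(c(OCc3ccccc3)c1OCc1ccccc1)O[C@H](c1ccc(OCc3ccccc3)cc1)[C@H](O)[C@H]2Sc1nc2ccccc2s1 | intermediate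
19 | 3-O-acetate of 18 | Brc1cc2c(c(OCc3ccccc3)c1OCc1ccccc1)O[C@H](c1ccc(OCc3ccccc3)cc1)[C@H](OC(C)=O)[C@H]2Sc1nc2ccccc2s1 | intermediate
20 | dimer acetonide (upper: 6-Br, 3-OAc, 3,4-trans; lower: acetonide) | Brc1cc2c(c(OCc3ccccc3)c1OCc1ccccc1)O[C@H](c1ccc(OCc3ccccc3)cc1)[C@H](OC(C)=O)[C@H]2c1cc2c(c(OCc3ccccc3)c1OCc1ccccc1)O[C@H](c1ccc(OCc3ccccc3)cc1)[C@@H]3OC(C)(C)O[C@@H]32 | intermediate
21 | dimer thioether alcohol (lower: 3-OH, 3,4-trans 4-S-benzothiazolyl) | Brc1cc2c(c(OCc3ccccc3)c1OCc1ccccc1)O[C@H](c1ccc(OCc3ccccc3)cc1)[C@H](OC(C)=O)[C@H]2c1cc2c(c(OCc3ccccc3)c1OCc1ccccc1)O[C@H](c1ccc(OCc3ccccc3)cc1)[C@H](O)[C@H]2Sc1nc2ccccc2s1 | intermediate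
22 | dimer thioether diacetate | Brc1cc2c(c(OCc3ccccc3)c1OCc1ccccc1)O[C@H](c1ccc(OCc3ccccc3)cc1)[C@H](OC(C)=O)[C@H]2c1cc2c(c(OCc3ccccc3)c1OCc1ccccc1)O[C@H](c1ccc(OCc3ccccc3)cc1)[C@H](OC(C)=O)[C@H]2Sc1nc2ccccc2s1 | intermediate
23 | protected trimer (upper: 6-Br, 3-OAc; middle: 3-OAc; lower: acetonide) | Brc1cc2c(c(OCc3ccccc3)c1OCc1ccccc1)O[C@H](c1ccc(OCc3ccccc3)cc1)[C@H](OC(C)=O)[C@H]2c1cc2c(c(OCc3ccccc3)c1OCc1ccccc1)O[C@H](c1ccc(OCc3ccccc3)cc1)[C@H](OC(C)=O)[C@H]2c1cc2c(c(OCc3ccccc3)c1OCc1ccccc1)O[C@H](c1ccc(OCc3ccccc3)cc1)[C@@H]3OC(C)(C)O[C@@H]32 | intermediate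
24 | trimer diol acetonide | Brc1cc2c(c(OCc3ccccc3)c1OCc1ccccc1)O[C@H](c1ccc(OCc3ccccc3)cc1)[C@H](O)[C@H]2c1cc2c(c(OCc3ccccc3)c1OCc1ccccc1)O[C@H](c1ccc(OCc3ccccc3)cc1)[C@H](O)[C@H]2c1cc2c(c(OCc3ccccc3)c1OCc1ccccc1)O[C@H](c1ccc(OCc3ccccc3)cc1)[C@@H]3OC(C)(C)O[C@@H]32 | intermediate
25 | nona-O-benzyl bromo trimer tetraol (lower unit all-cis 3,4-diol) | Brc1cc2c(c(OCc3ccccc3)c1OCc1ccccc1)O[C@H](c1ccc(OCc3ccccc3)cc1)[C@H](O)[C@H]2c1cc2c(c(OCc3ccccc3)c1OCc1ccccc1)O[C@H](c1ccc(OCc3ccccc3)cc1)[C@H](O)[C@H]2c1cc2c(c(OCc3ccccc3)c1OCc1ccccc1)O[C@H](c1ccc(OCc3ccccc3)cc1)[C@H](O)[C@@H]2O | intermediate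
26 | CNP0140823.1: upper and middle units (2R,3R,4S), lower unit (2R,3R,4R) | Oc1ccc([C@H]2Oc3c(ccc(O)c3O)[C@H](c3cc4c(c(O)c3O)O[C@H](c3ccc(O)cc3)[C@H](O)[C@H]4c3cc4c(c(O)c3O)O[C@H](c3ccc(O)cc3)[C@H](O)[C@@H]4O)[C@H]2O)cc1 | target

**Step count and risks**

Total step count: 19. Longest linear sequence: 19 steps (1 → 26; monomer 16 from step 9 is drawn on again in steps 13 and 16).

Steps most likely to fail:

1. Step 8. The anion relay may break down after ring closure: the C8 aryllithium can be protonated by the amine or can metalate a benzylic ether C–H before boron is delivered, so that the chroman forms without its 8-oxygen. Fallback, from 11: the two events are separated. Compound 11 is cyclised with LiTMP in THF and the anion is simply protonated (MeOH quench) to give the C8-unsubstituted all-cis chroman acetonide F1. Its C8–H, flanked by O1 and the 7-benzyloxy group, is then removed by directed ortho-lithiation under in situ-quench conditions (LiTMP with B(OiPr)3 present, THF, −78 → 0 °C), and oxidation of the boronate (H2O2, AcOH) rejoins the route at 15.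

2. Step 13 (the same applies to step 16). Under the buffered silver conditions the acetonide of the nucleophile may still ionise and oligomerise, or the cation may decay by elimination before the weakly nucleophilic pyrogallol-type ring captures it. Fallback, from 16 and 17: 16 is hydrolysed (aq. AcOH, THF) to the all-cis monomer diol F2, which is closed to the monomer cyclic carbonate F3 (1,1'-carbonyldiimidazole, toluene, 60 °C), a nucleophile whose C4–O bond is deactivated. F3 is coupled with bromo acetonide 17 itself under hard Lewis acid catalysis (TMSOTf, CH2Cl2, −78 → −40 °C), where the acetonide oxygen is the leaving group and ionisation is reversible, to give the dimer carbonate F4 (upper 3-OH free). Methanolysis (K2CO3, MeOH/THF) gives the dimer triol F5, thiolysis as in step 14 gives the dimer thioether diol F6, and double acetylation (Ac2O, pyridine, DMAP) returns to 22.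

3. Step 18. The acid needed to open the cis-fused acetonide may also ionise the benzylic C4–O bond of the lower unit, with epimerisation at C4 or solvolysis. Fallback, from 23: the C4–O bond is not preserved but re-made under neighbouring-group control (Woodward-type cis-hydroxylation). Thiolysis of 23 as in step 14 gives the trimer thioether alcohol F7, and acetylation gives the trimer thioether triacetate F8. Silver-promoted ionisation in wet THF (AgBF4, 2,6-di-tert-butyl-4-methylpyridine, H2O) lets water open the C3/C4 acetoxonium ion at its central carbon to give the trimer cis-hydroxy acetate F9 (drawn as the 3-acetate; acyl migration to O4 is immaterial). Methanolysis of all three acetates (K2CO3, MeOH/THF) rejoins the route at 25.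

Further compounds
F1 | step 8 | all-cis (2R)-7-(benzyloxy)-2-[4-(benzyloxy)phenyl]-3,4-O-isopropylidenechroman-3,4-diol (C8–H) | c1cc2c(cc1OCc1ccccc1)O[C@H](c1ccc(OCc3ccccc3)cc1)[C@@H]3OC(C)(C)O[C@@H]32
F2 | step 13 | (2R,3R,4R)-7,8-bis(benzyloxy)-2-[4-(benzyloxy)phenyl]chroman-3,4-diol | c1cc2c(c(OCc3ccccc3)c1OCc1ccccc1)O[C@H](c1ccc(OCc3ccccc3)cc1)[C@H](O)[C@@H]2O
F3 | step 13 | 3,4-cyclic carbonate of F2 | c1cc2c(c(OCc3ccccc3)c1OCc1ccccc1)O[C@H](c1ccc(OCc3ccccc3)cc1)[C@@H]3OC(=O)O[C@@H]32
F4 | step 13 | dimer carbonate (upper: 6-Br, 3-OH, 3,4-trans; lower: cyclic carbonate) | Brc1cc2c(c(OCc3ccccc3)c1OCc1ccccc1)O[C@H](c1ccc(OCc3ccccc3)cc1)[C@H](O)[C@H]2c1cc2c(c(OCc3ccccc3)c1OCc1ccccc1)O[C@H](c1ccc(OCc3ccccc3)cc1)[C@@H]3OC(=O)O[C@@H]32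
F5 | step 13 | dimer triol (upper 3-OH; lower all-cis 3,4-diol) | Brc1cc2c(c(OCc3ccccc3)c1OCc1ccccc1)O[C@H](c1ccc(OCc3ccccc3)cc1)[C@H](O)[C@H]2c1cc2c(c(OCc3ccccc3)c1OCc1ccccc1)O[C@H](c1ccc(OCc3ccccc3)cc1)[C@H](O)[C@@H]2O
F6 | step 13 | dimer thioether diol (upper 3-OH; lower 3-OH, 3,4-trans 4-S-benzothiazolyl) | Brc1cc2c(c(OCc3ccccc3)c1OCc1ccccc1)O[C@H](c1ccc(OCc3ccccc3)cc1)[C@H](O)[C@H]2c1cc2c(c(OCc3ccccc3)c1OCc1ccccc1)O[C@H](c1ccc(OCc3ccccc3)cc1)[C@H](O)[C@H]2Sc1nc2ccccc2s1
F7 | step 18 | trimer thioether alcohol (upper and middle 3-OAc; lower 3-OH, 3,4-trans 4-S-benzothiazolyl) | Brc1cc2c(c(OCc3ccccc3)c1OCc1ccccc1)O[C@H](c1ccc(OCc3ccccc3)cc1)[C@H](OC(C)=O)[C@H]2c1cc2c(c(OCc3ccccc3)c1OCc1ccccc1)O[C@H](c1ccc(OCc3ccccc3)cc1)[C@H](OC(C)=O)[C@H]2c1cc2c(c(OCc3ccccc3)c1OCc1ccccc1)O[C@H](c1ccc(OCc3ccccc3)cc1)[C@H](O)[C@H]2Sc1nc2ccccc2s1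
F8 | step 18 | trimer thioether triacetate | Brc1cc2c(c(OCc3ccccc3)c1OCc1ccccc1)O[C@H](c1ccc(OCc3ccccc3)cc1)[C@H](OC(C)=O)[C@H]2c1cc2c(c(OCc3ccccc3)c1OCc1ccccc1)O[C@H](c1ccc(OCc3ccccc3)cc1)[C@H](OC(C)=O)[C@H]2c1cc2c(c(OCc3ccccc3)c1OCc1ccccc1)O[C@H](c1ccc(OCc3ccccc3)cc1)[C@H](OC(C)=O)[C@H]2Sc1nc2ccccc2s1
F9 | step 18 | trimer cis-hydroxy acetate (lower unit 3-OAc, 4-OH cis) | Brc1cc2c(c(OCc3ccccc3)c1OCc1ccccc1)O[C@H](c1ccc(OCc3ccccc3)cc1)[C@H](OC(C)=O)[C@H]2c1cc2c(c(OCc3ccccc3)c1OCc1ccccc1)O[C@H](c1ccc(OCc3ccccc3)cc1)[C@H](OC(C)=O)[C@H]2c1cc2c(c(OCc3ccccc3)c1OCc1ccccc1)O[C@H](c1ccc(OCc3ccccc3)cc1)[C@H](OC(C)=O)[C@@H]2O
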